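I started from Friday's run and its neighbours, with Saturday's flask still to come.

in all of them: free catalyst 0.00360 M
- Friday's: substrate 0.120 M; partner 0.180 M
- Tuesday's: substrate 0.0720 M; partner 0.132 M
- Sunday's: substrate 0.120 M; partner 0.180 M; product 0.0600 M
- Wednesday's: substrate 0.120 M; partner 0.270 M
- Saturday's: substrate 0.0480 M; partner 0.180 M; time 14 min

| run | time / min | [product] / M |
|---|---|---|
| Friday's run | 0.62 | 0.0038 |
| Friday's run | 1.9 | 0.0121 |
| Friday's run | 3.6 | 0.0229 |
| Friday's run | 5.7 | 0.0324 |
| Friday's run | 8.2 | 0.0436 |
| Friday's run | 11 | 0.0553 |
| Friday's run | 14 | 0.0597 |
| Tuesday's run | 0.62 | 0.0013 |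
| Tuesday's run | 1.9 | 0.0068 |
| Tuesday's run | 3.6 | 0.0144 |
| Tuesday's run | 5.7 | 0.0209 |
| Tuesday's run | 8.2 | 0.0276 |
| Tuesday's run | 11 | 0.0348 |
| Tuesday's run | 14 | 0.0403 |
| Sunday's run | 0.62 | 0.0635 |
| Sunday's run | 1.9 | 0.0717 |
| Sunday's run | 3.6 | 0.0824 |
| Sunday's run | 5.7 | 0.0936 |
| Sunday's run | 8.2 | 0.1035 |
| Sunday's run | 11 | 0.1132 |
| Sunday's run | 14 | 0.1198 |
| Wednesday's run | 0.62 | 0.0032 |
| Wednesday's run | 1.9 | 0.0142 |
| Wednesday's run | 3.6 | 0.0243 |
| Wednesday's run | 5.7 | 0.0372 |
| Wednesday's run | 8.2 | 0.0476 |
| Wednesday's run | 11 | 0.0558 |
| Wednesday's run | 14 | 0.0655 |

(readings scatter by 0.001 M)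

- order of the initial rate in [substrate], near the charge of the Friday's run, the rate being that where two percent of its substrate are product (one fixed amount of product, the same in the runs compared)
- order of the initial rate in [partner], near the charge of the Friday's run, the rate being that where two percent of its substrate are product
- the Tuesday's run starts with 0.0480 M less of substrate and of partner than the Friday's run, and with no product. Compared where both hold the same amount of substrate, once fifteen percent of what the Tuesday's run was charged with has turned into product, is the Tuesday's run faster, slower or alike (within a tenth)?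
- product in the Saturday's run at 14 min, as a share of the substrate charged

- Overall: substrate + partner -> product, with free catalyst as catalyst.
- Constant volume, constant temperature.
- An order is taken over about fifteen percent of the charge, up and down.

Sunday's run was Friday's charge with 0.0600 M of product added, and its first slope, 0.00634 M/min, read like Friday's 0.00641 M/min, so I set product aside. Yet the rate seemed to fade with age, and I measured that fading in two ways.

The first way needed no order. Tuesday's run is a same-excess experiment: like Friday's, it was charged with 0.0600 M more partner than substrate. Friday's run held 0.0647 M of substrate at 11 min, and Tuesday's held 0.0641 M across its first window, at a mean age of 2.11 min. Tuesday's slope there, 0.00440 M/min, was faster than Friday's 0.00278 M/min, read around a mean age of 11.1 min.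

  age difference / ln(rate ratio) = 8.99 min / ln(1.58) = 19.6 min

The second way stayed inside Sunday's run and removed the loss of substrate with an order n. I read n from Friday's and Tuesday's first slopes, with substrate and partner falling together, as 0.738. Sunday's substrate went from 0.107 M to 0.0683 M between its windows, and its slope fell to 0.00281 M/min.

  age difference / [ln(slope ratio) − n ln(substrate ratio)] = 18.6 min

The two share Tuesday's first slope, and a high reading there shortens both, so their closeness is no independent check. The fading time τ, the time in which the rate at fixed composition falls by a factor e, I took as their mean, 19.1 min.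

A fading rate runs on working minutes, θ = τ(1 − e^(−t/τ)). If the rate goes as S^n e^(−t/τ) at one partner charge, with S the substrate, and f is the share of substrate left, then 1 − f^m grows in step with θ divided by the charged substrate to the power m, where m = 1 − n = 0.262. Friday's and Saturday's flasks share 0.180 M of partner, and at 14 min both have had 9.92 min of working time. So I scaled Friday's reading:

  Friday: 1 − f^m = 0.165
  Saturday: 1 − f^m = 0.210, so product = 59.3%

The forecast gave orders of 0.7 and 0.18, Tuesday's run faster, and 59% for Saturday. Its ground for the fading was that “The older mixture is slower, with no product effect”. My n, unlike its order, has partner mixed in.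

    free catalyst + substrate → loaded catalyst + by-product (145.2 /M/min)
    loaded catalyst + partner → product + free catalyst (29.46 /M/min)
    2 partner → lost reagent (0.5142 /M/min)
    2 free catalyst ⇌ resting dimer, settled at all times (3650 /M)

The flask gave orders of 0.69 and 0.33, Tuesday's run faster, and 63.9% for Saturday. By the step to lost reagent, Friday's partner has a first half-life of 5.40 min, shorter than τ. Through my rule, Saturday's figure corresponds to 11.1 min of working time, against the 9.92 min I allowed. In Wednesday's run, product reached a quarter of the charge at 4.44 min and half at 12.0 min, a ratio of 2.70 on the clock, 2.25 in working minutes, and 2.29 by the rule.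

All runs were generated by integration for an exercise; scatter was added.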